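All runs come from a simulation from invented constants, and the scatter is random.

You ask for a quick number for the target in the flask at 6.0 h, and your hunch is that the flat readings mean a dead flask. This is what I have:

| flask | solid substrate | first nucleophile | second nucleophile | temperature | remark | time |
|---|---|---|---|---|---|---|
| violet | 0.20 M | 1.2 equiv | 1.1 equiv | 5 °C | the very flask that is asked about, followed so far |  |
| ochre | 0.20 M | 0.60 equiv | 1.1 equiv | 0 °C | run made earlier |  |
| flask | 0.20 M | 1.20 equiv | 1.10 equiv | 5 °C |  | 6.0 h |

| run | time / min | target / % |
|---|---|---|
| violet | 25.0 | 16.1 |
| violet | 80.0 | 11.1 |
| violet | 120 | 10.6 |
| violet | 180 | 10.8 |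
| violet | 300 | 11.4 |
| violet | 360 | 10.9 |
| ochre | 2.50 | 10.5 |
| ochre | 5.00 | 23.1 |
| ochre | 8.00 | 27.0 |
| ochre | 10.0 | 27.3 |
| ochre | 12.0 | 26.7 |
| ochre | 15.0 | 24.3 |

(standard deviation of a reading: 0.3 percentage points)

- target, in percent of the solid substrate first charged, at 6.0 h
- the remedy with the largest gain of target, or "none" below 2 percentage points (oak / birch / larch / elm / none)
- target present, with what was taken out counted in, in percent of the solid substrate first charged, after birch
- target present, with what was taken out counted in, in percent of the solid substrate first charged, after elm

- oak: at 6.0 h take out 90% of the target then present, then wait 3.0 h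
- birch: at 6.0 h add second nucleophile, 100% of the amount charged, then wait 3.0 h
- larch: change nothing and wait 3.0 h more
- elm: at 6.0 h raise the temperature by 25 K, then wait 3.0 h

- given per volume of solution although it is solid: solid substrate
- removed target is counted in
- what was read earlier has a scatter of 0.3 percentage points, one standard deviation
- at the start none of the solid substrate is in solution
- additions bring no volume worth counting

I take the flat level as the large thing and reckon only the correction to it. The violet readings from 120 min on average 10.9%; this mean, the target the run holds once its fall has ended, I call the resting level. The excess over it is 5.2 percentage points at 25.0 min but 0.18 points at 80.0 min, less than the scatter of 0.3 points, so I add no correction and say 10.9% at 6.0 h.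

The flat stretch of the violet run does not tell a stopped flask from a balanced one. Both nucleophiles were charged above one equivalent, at 1.20 equiv and 1.10 equiv, so I bet on a balance, thermodynamic control of the target against some partner. The resting level is then a fixed share of a pool. If a fraction of the target is taken out, the pool shrinks by that amount and the rest refills to the same share, so the gain is the amount removed times one minus the share. The pool cannot exceed the charge, so on this bet the share is at least 10.9%, and oak gains at most 8.8 points. On the same bet larch gains nothing, and these readings do not size what elm does to a balance.

The forecast gives 10.9%, best none, 4% after birch and 10.9% after elm, holding that “Waiting, warming or removing target changes little, since nothing is left to react.”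

The flask gives 10.8% at 6.0 h, 10.8% after birch and 46.0% after elm, and the best remedy is elm, with a gain of 35 points.

    starting material → intermediate (k = 0.00800 /s, Ea = 74.0 kJ/mol)
    first nucleophile + intermediate → target (k = 1.80 /M/s, Ea = 52.0 kJ/mol)
    second nucleophile + intermediate → other capture product (k = 1.30 /M/s, Ea = 44.0 kJ/mol)
    starting material + intermediate → side product (k = 0.00380 /M/s, Ea = 43.0 kJ/mol)
    solid substrate ⇌ starting material, rate k5*(cs5 - [starting material]) while solid is left; crystals form when [starting material] > cs5 (solubility = 0.160 M, k = 0.0160 /s)
    target ⇌ isomer of the product (K = 4.40, k = 0.00140 /s, Ea = 77.0 kJ/mol, ΔH = −79.0 kJ/mol)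
    (constants at 5 °C)

With the step from target to isomer of the product struck out, the flask holds 58.1% of target at 6.0 h, which makes the resting level, as read, a share of 0.188 of the pool of target and isomer of the product. Oak then reckons at 8 points, and the flask gives 7.9 points. The neighbour with 0.480 equiv of first nucleophile has target and isomer of the product together at 34.3%, so the same share gives 6.45%, and that neighbour stands at 6.35%.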